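**Retrosynthetic overview**

- Target ⇒ hydroxide opening of a dearomatised enol lactone ⇒ palladium-catalysed asymmetric dearomative C-prenylation of a fully substituted pyrano[2,3-f]chromene-dione phenol ⇒ sp3–sp2 Negishi coupling of an aryl bromide with a (cyclobutyl)methyl iodide.
- Aryl bromide ⇐ phloroglucinol: C-acylation, alkaloid-catalysed oxa-Michael closure (cis-2,3-dimethylchromanone ring), carbene-catalysed annulation with cinnamaldehyde (dihydropyranone ring and benzylic centre), bromination of the last free ring carbon.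
- Cyclobutyl iodide ⇐ catalytic asymmetric [2+2] of a tetrasubstituted 2,3-dienoate with O-silylated allyl alcohol (all ten carbons of the monoterpene unit), then ester reduction and allylic diazene transposition to the isopropenyl group.
- Enabling feature: in the cyclobutane the CMe2 carbon lies between the CH that carries the CH2 link and the CH that carries isopropenyl, with a ring CH2 opposite. This is the [2+2] retron of a terminal alkene (ring CH2–CH) and the Me2C=C end of an allene whose third carbon becomes the isopropenyl carbon.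
- Ring order: cyclobutane (step 4), chromanone ring (step 10), lactone ring (step 11); the carbocycle is dearomatised in step 14 and the lactone opened in step 15.

Key step: step 4

Assumption: in step 11 the cinnamoyl unit is taken to be delivered from the 7-oxygen of 23 to C8 and not to C6, as C–C bond formations tethered to O7 of 5-hydroxychroman-4-ones generally are, the 5-OH staying locked in its hydrogen bond to the ketone.

**Route**

Step 1
Reactants: 1 2-bromopropanoyl bromide (racemic); 2 2,2,2-trifluoroethanol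
Product: 3 2,2,2-trifluoroethyl 2-bromopropanoate (racemic)
Conditions: pyridine (1.1 equiv), CH2Cl2, 0 °C to rt
Reagents that add atoms: 2,2,2-trifluoroethanol 2, OCC(F)(F)F
Why: Acyl substitution of an acyl bromide by an alcohol (esterification) installs the activated ester; the racemic α-centre is erased in step 3.

Step 2
Reactants: 3 2,2,2-trifluoroethyl 2-bromopropanoate; 4 triphenylphosphine
Product: 5 triphenyl[1-oxo-1-(2,2,2-trifluoroethoxy)propan-2-yl]phosphonium bromide
Conditions: toluene, 80 °C
Reagents that add atoms: triphenylphosphine 4, c1ccc(cc1)P(c1ccccc1)c1ccccc1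
Why: SN2 quaternisation of the phosphine by the secondary α-bromo ester (phosphonium salt formation) is the standard entry to α-methyl stabilised ylides.

Step 3
Reactants: 5 phosphonium bromide; 6 2-methylpropanoyl chloride
Product: 9 2,2,2-trifluoroethyl 2,4-dimethylpenta-2,3-dienoate, via phosphorus ylide 7 (not isolated), via dimethylketene 8 (not isolated)
Conditions: Et3N (2.2 equiv), CH2Cl2, 0 °C to rt
Reagents that add atoms: 2-methylpropanoyl chloride 6, CC(C)C(Cl)=O
Why: Wittig olefination of a ketene made in situ from the acid chloride by the stabilised ylide is the usual allenoate synthesis; the allene is achiral because one end carries two methyl groups.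

Step 4
Reactants: 9 2,2,2-trifluoroethyl 2,4-dimethylpenta-2,3-dienoate; 10 (allyloxy)(tert-butyl)dimethylsilane
Product: 11 2,2,2-trifluoroethyl 2-[(3S)-3-({[tert-butyl(dimethyl)silyl]oxy}methyl)-2,2-dimethylcyclobutylidene]propanoate (alkene isomers, both converge in step 6)
Conditions: 3,3-diphenyl-1-(o-tolyl)tetrahydro-1H,3H-pyrrolo[1,2-c][1,3,2]oxazaborole (20 mol %, enantiomer chosen for the 3S configuration of 11), AlBr3 (16 mol %), 10 (3 equiv), CH2Cl2, −78 to −40 °C
Reagents that add atoms: (allyloxy)(tert-butyl)dimethylsilane 10, C=CCO[Si](C)(C)C(C)(C)C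
Why: Lewis-acid-catalysed allenoate–alkene [2+2] cycloaddition: the AlBr3-activated chiral oxazaborolidine binds the ester carbonyl of 9, the terminal CH2 of 10 attacks the central allene carbon first, and positive charge builds on the internal alkene carbon opposite a catalyst-bound dienolate. The four-membered ring then closes by collapse of this 1,4-dipole, the gem-dimethyl terminus of the dienolate bonding to the internal alkene carbon, so the ring-closing bond is the one between the CMe2 carbon and the CH that carries the CH2O arm (stepwise-asynchronous 2+2, the only ring size the four-atom dipole allows). The closest known reaction type is the oxazaborolidine- or EtAlCl2-promoted [2+2] of 2,3-dienoates, gem-dimethyl-terminated ones included, with unactivated terminal alkenes to give 1,3-substituted alkylidenecyclobutanes. The one new stereocentre, the ring CH bearing CH2OTBS, is set by the catalyst, which shields one face of the bound allenoate so that 10 approaches with a single enantiotopic face (one calibration run settles the choice of catalyst enantiomer); the neighbouring ring carbon stays sp2 and is set in step 6. The step needs Markovnikov regioselectivity (secured by the monosubstituted alkene, which places the CH next to CMe2), closure at the dimethyl terminus and not at the ester-bearing carbon (secured because that carbon is fully substituted and closure there would forfeit ester conjugation), and tolerance of the silyl ether (bulky, weakly basic oxygen at low temperature).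

Step 5
Reactants: 11 cyclobutylidene ester
Product: 12 2-[(3S)-3-({[tert-butyl(dimethyl)silyl]oxy}methyl)-2,2-dimethylcyclobutylidene]propan-1-ol
Conditions: i-Bu2AlH (2.5 equiv), CH2Cl2, −78 °C; aq. potassium sodium tartrate (KNaC4H4O6)
Reagents that add atoms: none
Why: 1,2-Reduction of the conjugated activated ester by the aluminium hydride gives the allylic alcohol and leaves the silyl ether and the ring stereocentre untouched.

Step 6
Reactants: 12 allylic alcohol; 13 2-nitrobenzenesulfonohydrazide
Product: 16 tert-butyl{[(1S,3S)-2,2-dimethyl-3-(prop-1-en-2-yl)cyclobutyl]methoxy}dimethylsilane, via sulfonylhydrazine adduct 14 (not isolated), via allylic diazene 15 (not isolated)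
Conditions: PPh3, diethyl azodicarboxylate, THF, −30 °C, then 23 °C
Reagents that add atoms: none
Why: Mitsunobu N-alkylation of the sulfonylhydrazide, loss of sulfinic acid and retro-ene loss of N2 from the allylic diazene (reductive 1,3-transposition of an allylic alcohol) move the double bond out to the isopropenyl group, the hydrogen being delivered to the ring carbon on the face away from the CH2OTBS-bearing substituent, as additions to 3-substituted cyclobutanones and methylenecyclobutanes go, which should give the cis-1,3 isomer.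

Step 7
Reactants: 16 silyl ether
Product: 17 [(1S,3S)-2,2-dimethyl-3-(prop-1-en-2-yl)cyclobutyl]methanol
Conditions: Bu4NF, THF, 0 °C to rt
Reagents that add atoms: none
Why: Fluoride-mediated desilylation is neutral enough to leave the acid-sensitive isopropenylcyclobutane intact.

Step 8
Reactants: 17 alcohol; 18 iodine
Product: 19 (1S,3S)-1-(iodomethyl)-2,2-dimethyl-3-(prop-1-en-2-yl)cyclobutane
Conditions: PPh3, imidazole, CH2Cl2, 0 °C to rt, dark
Reagents that add atoms: iodine 18, II
Why: Appel-type iodination proceeds by SN2 at the primary carbon under non-acidic conditions and does not involve either ring stereocentre.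

Step 9
Reactants: 20 phloroglucinol; 21 (E)-2-methylbut-2-enoyl chloride
Product: 22 (E)-2-methyl-1-(2,4,6-trihydroxyphenyl)but-2-en-1-one
Conditions: AlCl3 (3 equiv), PhNO2, 0 °C to rt; cold aq. HCl
Reagents that add atoms: (E)-2-methylbut-2-enoyl chloride 21, C/C=C(\C)C(Cl)=O
Why: Friedel–Crafts C-acylation of the symmetric triol has no regiochemical issue and stops at monoacylation because the acyl group deactivates the ring.

Step 10
Reactants: 22 acylphloroglucinol
Product: 23 (2R,3S)-5,7-dihydroxy-2,3-dimethyl-2,3-dihydro-4H-chromen-4-one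
Conditions: (−)-quinine (10 mol %), PhCl–THF, 15 °C
Reagents that add atoms: none
Why: Cinchona-alkaloid-catalysed intramolecular oxa-Michael addition (6-endo-trig) of the ion-paired phenoxide to one face of the enone sets C2 as R, and kinetic protonation of the ring enol anti to the new C2 methyl sets C3 as S, giving the cis isomer.

Step 11
Reactants: 23 chromanone; 24 (E)-cinnamaldehyde
Product: 25 (2R,3S,10S)-5-hydroxy-2,3-dimethyl-10-phenyl-2,3,9,10-tetrahydro-4H,8H-pyrano[2,3-f]chromene-4,8-dione
Conditions: aminoindanol-derived N-mesityl triazolium chloride [(5aS,10bR), 10 mol %], i-Pr2NEt (20 mol %), 3,3',5,5'-tetra-tert-butyldiphenoquinone (1.1 equiv), toluene, rt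
Reagents that add atoms: (E)-cinnamaldehyde 24, O=C/C=C/c1ccccc1
Why: Oxidative N-heterocyclic-carbene catalysis turns the enal into an α,β-unsaturated acyl azolium that is engaged through O7 and C8 (conjugate C–C bond formation, then lactonisation onto O7), the chiral triazolylidene fixing the face of the acyl azolium so that the benzylic centre should form as S (mirror-image catalyst if the sense is opposite).

Step 12
Reactants: 25 tricyclic lactone; 26 N-bromosuccinimide
Product: 27 (2R,3S,10S)-6-bromo-5-hydroxy-2,3-dimethyl-10-phenyl-2,3,9,10-tetrahydro-4H,8H-pyrano[2,3-f]chromene-4,8-dione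
Conditions: MeCN, −20 °C
Reagents that add atoms: N-bromosuccinimide 26, O=C1CCC(=O)N1Br
Why: Electrophilic aromatic bromination can only take the single free ring position, which is ortho to the phenol.

Step 13
Reactants: 19 cyclobutylmethyl iodide; 27 aryl bromide; 28 zinc
Product: 30 (2R,3S,10S)-6-{[(1R,3S)-2,2-dimethyl-3-(prop-1-en-2-yl)cyclobutyl]methyl}-5-hydroxy-2,3-dimethyl-10-phenyl-2,3,9,10-tetrahydro-4H,8H-pyrano[2,3-f]chromene-4,8-dione, via alkylzinc iodide 29 (not isolated)
Conditions: (i) Zn dust, LiCl, THF, 35 °C; (ii) 27, Pd(OAc)2 (4 mol %), SPhos (8 mol %), THF, 45 °C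
Reagents that add atoms: iodide 19 (through its zinc reagent 29), C=C(C)[C@@H]1C[C@H](CI)C1(C)C
Why: Zinc insertion and Negishi sp3–sp2 cross-coupling join the fragments under neutral conditions that spare lactone, ketone and chelated phenol, the bulky biarylphosphine allowing coupling at the di-ortho-substituted bromide; no stereocentre is touched.

Step 14
Reactants: 30 coupled phenol; 31 3-methylbut-2-en-1-yl acetate
Product: 32 (2R,3S,6R,10S)-6-{[(1R,3S)-2,2-dimethyl-3-(prop-1-en-2-yl)cyclobutyl]methyl}-2,3-dimethyl-6-(3-methylbut-2-en-1-yl)-10-phenyl-2,3,9,10-tetrahydro-4H,8H-pyrano[2,3-f]chromene-4,5,8(6H)-trione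
Conditions: Pd2(dba)3·CHCl3 (2.5 mol %), (R,R)-N,N'-(cyclohexane-1,2-diyl)bis[2-(diphenylphosphino)benzamide] (7.5 mol %), Cs2CO3 (1.2 equiv), 1,4-dioxane, rt
Reagents that add atoms: 3-methylbut-2-en-1-yl acetate 31, CC(C)=CCOC(C)=O
Why: Palladium-catalysed asymmetric allylic dearomatisation of a phenol (Tsuji–Trost type): the caesium phenoxide attacks the π-prenyl complex through its alkylated ortho carbon at the unsubstituted allyl terminus, the chiral diphosphine pocket selecting the face so that the quaternary carbon should form as R (antipodal ligand if the sense is opposite), while O-allylation stays reversible under zerovalent palladium.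

Step 15
Reactants: 32 dearomatised enol lactone; 33 lithium hydroxide
Product: 34 (3S)-3-[(2R,3S,6R)-6-{[(1R,3S)-2,2-dimethyl-3-(prop-1-en-2-yl)cyclobutyl]methyl}-4-hydroxy-2,3-dimethyl-6-(3-methylbut-2-en-1-yl)-5,7-dioxo-3,5,6,7-tetrahydro-2H-chromen-8-yl]-3-phenylpropanoic acid (CNP0328119.1)
Conditions: LiOH (3 equiv), THF–H2O, 0 °C; then 1 M HCl to pH 3
Reagents that add atoms: lithium hydroxide 33, [Li+].[OH-]
Why: Saponification of the activated enol lactone (acyl–oxygen cleavage) frees the acid, the cross-conjugated triketone enolate formed at once shielding C3 from epimerisation, and acidification should give the enol tautomer of the target.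

**Compound list**

1 | 2-bromopropanoyl bromide (racemic) | CC(Br)C(Br)=O | starting material
2 | 2,2,2-trifluoroethanol | OCC(F)(F)F | starting material
3 | 2,2,2-trifluoroethyl 2-bromopropanoate (racemic) | CC(Br)C(=O)OCC(F)(F)F | intermediate
4 | triphenylphosphine | c1ccc(cc1)P(c1ccccc1)c1ccccc1 | starting material
5 | triphenyl[1-oxo-1-(2,2,2-trifluoroethoxy)propan-2-yl]phosphonium bromide (racemic) | CC(C(=O)OCC(F)(F)F)[P+](c1ccccc1)(c1ccccc1)c1ccccc1.[Br-] | intermediate
6 | 2-methylpropanoyl chloride | CC(C)C(Cl)=O | starting material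
7 | 2,2,2-trifluoroethyl 2-(triphenylphosphoranylidene)propanoate | CC(C(=O)OCC(F)(F)F)=P(c1ccccc1)(c1ccccc1)c1ccccc1 | intermediate
8 | dimethylketene | CC(C)=C=O | intermediate
9 | 2,2,2-trifluoroethyl 2,4-dimethylpenta-2,3-dienoate | CC(C)=C=C(C)C(=O)OCC(F)(F)F | intermediate
10 | (allyloxy)(tert-butyl)dimethylsilane | C=CCO[Si](C)(C)C(C)(C)C | starting material
11 | 2,2,2-trifluoroethyl 2-[(3S)-3-({[tert-butyl(dimethyl)silyl]oxy}methyl)-2,2-dimethylcyclobutylidene]propanoate | CC(C(=O)OCC(F)(F)F)=C1C[C@H](CO[Si](C)(C)C(C)(C)C)C1(C)C | intermediate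
12 | 2-[(3S)-3-({[tert-butyl(dimethyl)silyl]oxy}methyl)-2,2-dimethylcyclobutylidene]propan-1-ol | CC(CO)=C1C[C@H](CO[Si](C)(C)C(C)(C)C)C1(C)C | intermediate
13 | 2-nitrobenzenesulfonohydrazide | NNS(=O)(=O)c1ccccc1[N+](=O)[O-] | starting material
14 | N-{2-[(3S)-3-({[tert-butyl(dimethyl)silyl]oxy}methyl)-2,2-dimethylcyclobutylidene]propyl}-2-nitrobenzenesulfonohydrazide | CC(CN(N)S(=O)(=O)c1ccccc1[N+](=O)[O-])=C1C[C@H](CO[Si](C)(C)C(C)(C)C)C1(C)C | intermediate
15 | {2-[(3S)-3-({[tert-butyl(dimethyl)silyl]oxy}methyl)-2,2-dimethylcyclobutylidene]propyl}diazene | CC(CN=N)=C1C[C@H](CO[Si](C)(C)C(C)(C)C)C1(C)C | intermediate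
16 | tert-butyl{[(1S,3S)-2,2-dimethyl-3-(prop-1-en-2-yl)cyclobutyl]methoxy}dimethylsilane | C=C(C)[C@@H]1C[C@H](CO[Si](C)(C)C(C)(C)C)C1(C)C | intermediate
17 | [(1S,3S)-2,2-dimethyl-3-(prop-1-en-2-yl)cyclobutyl]methanol | C=C(C)[C@@H]1C[C@H](CO)C1(C)C | intermediate
18 | iodine | II | starting material
19 | (1S,3S)-1-(iodomethyl)-2,2-dimethyl-3-(prop-1-en-2-yl)cyclobutane | C=C(C)[C@@H]1C[C@H](CI)C1(C)C | intermediate
20 | phloroglucinol (benzene-1,3,5-triol) | Oc1cc(O)cc(O)c1 | starting material
21 | (E)-2-methylbut-2-enoyl chloride (tigloyl chloride) | C/C=C(\C)C(Cl)=O | starting material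
22 | (E)-2-methyl-1-(2,4,6-trihydroxyphenyl)but-2-en-1-one | C/C=C(\C)C(=O)c1c(O)cc(O)cc1O | intermediate
23 | (2R,3S)-5,7-dihydroxy-2,3-dimethyl-2,3-dihydro-4H-chromen-4-one | O=C1[C@@H](C)[C@@H](C)Oc2cc(O)cc(O)c12 | intermediate
24 | (E)-cinnamaldehyde | O=C/C=C/c1ccccc1 | starting material
25 | (2R,3S,10S)-5-hydroxy-2,3-dimethyl-10-phenyl-2,3,9,10-tetrahydro-4H,8H-pyrano[2,3-f]chromene-4,8-dione | O=C1C[C@@H](c2ccccc2)c2c(O1)cc(O)c1C(=O)[C@@H](C)[C@@H](C)Oc21 | intermediate
26 | N-bromosuccinimide | O=C1CCC(=O)N1Br | starting material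
27 | (2R,3S,10S)-6-bromo-5-hydroxy-2,3-dimethyl-10-phenyl-2,3,9,10-tetrahydro-4H,8H-pyrano[2,3-f]chromene-4,8-dione | O=C1C[C@@H](c2ccccc2)c2c(O1)c(Br)c(O)c1C(=O)[C@@H](C)[C@@H](C)Oc21 | intermediate
28 | zinc | [Zn] | starting material
29 | {[(1S,3S)-2,2-dimethyl-3-(prop-1-en-2-yl)cyclobutyl]methyl}zinc iodide | C=C(C)[C@@H]1C[C@H](C[Zn]I)C1(C)C | intermediate
30 | (2R,3S,10S)-6-{[(1R,3S)-2,2-dimethyl-3-(prop-1-en-2-yl)cyclobutyl]methyl}-5-hydroxy-2,3-dimethyl-10-phenyl-2,3,9,10-tetrahydro-4H,8H-pyrano[2,3-f]chromene-4,8-dione | O=C1C[C@@H](c2ccccc2)c2c(O1)c(C[C@H]3C[C@@H](C(C)=C)C3(C)C)c(O)c1C(=O)[C@@H](C)[C@@H](C)Oc21 | intermediate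
31 | 3-methylbut-2-en-1-yl acetate (prenyl acetate) | CC(C)=CCOC(C)=O | starting material
32 | (2R,3S,6R,10S)-6-{[(1R,3S)-2,2-dimethyl-3-(prop-1-en-2-yl)cyclobutyl]methyl}-2,3-dimethyl-6-(3-methylbut-2-en-1-yl)-10-phenyl-2,3,9,10-tetrahydro-4H,8H-pyrano[2,3-f]chromene-4,5,8(6H)-trione | O=C1C[C@@H](c2ccccc2)C2=C(O1)[C@@](CC=C(C)C)(C[C@H]3C[C@@H](C(C)=C)C3(C)C)C(=O)C3=C2O[C@H](C)[C@H](C)C3=O | intermediate
33 | lithium hydroxide | [Li+].[OH-] | starting material
34 | (3S)-3-[(2R,3S,6R)-6-{[(1R,3S)-2,2-dimethyl-3-(prop-1-en-2-yl)cyclobutyl]methyl}-4-hydroxy-2,3-dimethyl-6-(3-methylbut-2-en-1-yl)-5,7-dioxo-3,5,6,7-tetrahydro-2H-chromen-8-yl]-3-phenylpropanoic acid | C=C(C)[C@@H]1C[C@H](C[C@@]2(CC=C(C)C)C(=O)C3=C(O)[C@@H](C)[C@@H](C)OC3=C([C@@H](CC(=O)O)c3ccccc3)C2=O)C1(C)C | target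

**Step count**

Total steps: 15. Longest linear sequence: 11 steps (steps 1–8, then 13–15); the core branch (steps 9–12) joins at step 13.

**Steps most likely to fail, with fallbacks**

Step 4. The allenoate may fail to engage the oxygen-bearing terminal alkene (sequestration of the Lewis acid, isomerisation of the allenoate to a 2,4-dienoate), or enantiofacial discrimination may be weak. The fallback sets out from 10 (with 6) and still closes the ring through the same CMe2–CH bond, by a keteniminium [2+2]. Acid chloride 6 and the appropriate enantiomer of trans-2,5-dimethylpyrrolidine (Et3N, CH2Cl2) give the amide 1-(trans-2,5-dimethylpyrrolidin-1-yl)-2-methylpropan-1-one F1. Tf2O and 2,4,6-collidine convert F1 into the C2-symmetric keteniminium triflate, which adds to 10 (CH2Cl2, reflux). Aqueous hydrolysis of the cyclobutaniminium salt gives (3S)-3-({[tert-butyl(dimethyl)silyl]oxy}methyl)-2,2-dimethylcyclobutan-1-one F2, the auxiliary selecting the alkene face. Reductive cyanation with p-toluenesulfonylmethyl isocyanide (t-BuOK, EtOH, DME) gives the nitrile 3-({[tert-butyl(dimethyl)silyl]oxy}methyl)-2,2-dimethylcyclobutane-1-carbonitrile F3. MeLi, then aq. NH4Cl and equilibration with NaOMe in MeOH, should give the cis methyl ketone 1-[(1R,3S)-3-({[tert-butyl(dimethyl)silyl]oxy}methyl)-2,2-dimethylcyclobutyl]ethan-1-one F4. Wittig methylenation (Ph3P=CH2, THF) comes back to the route at 16.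

Step 14. Facial selection at the new quaternary carbon may be poor, or prenyl may be delivered to oxygen or through its substituted terminus. The fallback sets out from 30. Aqueous KOH (0 °C) opens the lactone to the tripotassium salt of the hydroxy acid (3S)-3-[(2R,3S)-6-{[(1R,3S)-2,2-dimethyl-3-(prop-1-en-2-yl)cyclobutyl]methyl}-5,7-dihydroxy-2,3-dimethyl-4-oxo-3,4-dihydro-2H-chromen-8-yl]-3-phenylpropanoic acid F5. This is alkylated in the same aqueous phase with prenyl bromide, the classical dearomatising C-prenylation of an acylphloroglucinol polyanion at the alkylated carbon flanked by two phenoxides. Acidification gives 34 together with its epimer at the quaternary carbon. The two are diastereomers and are separated by preparative reversed-phase chromatography, so the fallback comes back at 34.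

Step 11. The annulation may leak to C6, stop at the 7-O-cinnamate, or erode the cis-chromanone through base-mediated epimerisation. The fallback sets out from 23 and builds the pyranone ring stepwise. Propargyl bromide and K2CO3 (acetone) alkylate only the free 7-OH to give (2R,3S)-5-hydroxy-2,3-dimethyl-7-(prop-2-yn-1-yloxy)-2,3-dihydro-4H-chromen-4-one F6. Thermal aryl propargyl ether Claisen rearrangement with hydrogen shift and oxa-6π closure (N,N-diethylaniline, 190 °C) gives the angular 2H-pyran (2R,3S)-5-hydroxy-2,3-dimethyl-2,3-dihydro-4H,8H-pyrano[2,3-f]chromen-4-one F7. Allylic oxidation with pyridinium chlorochromate, C5H5NH[CrO3Cl] (CH2Cl2, reflux), gives the pyranone (2R,3S)-5-hydroxy-2,3-dimethyl-2,3-dihydro-4H,8H-pyrano[2,3-f]chromene-4,8-dione F8. Rhodium-catalysed asymmetric 1,4-addition of PhB(OH)2 (Rh(acac)(C2H4)2, (S)-SEGPHOS, dioxane–H2O, 60 °C) comes back to the route at 25.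

**Further compounds**

F1 | step 4 | 1-(trans-2,5-dimethylpyrrolidin-1-yl)-2-methylpropan-1-one (one enantiomer, drawn without stereodescriptors) | CC(C)C(=O)N1C(C)CCC1C
F2 | step 4 | (3S)-3-({[tert-butyl(dimethyl)silyl]oxy}methyl)-2,2-dimethylcyclobutan-1-one | O=C1C[C@H](CO[Si](C)(C)C(C)(C)C)C1(C)C
F3 | step 4 | (3S)-3-({[tert-butyl(dimethyl)silyl]oxy}methyl)-2,2-dimethylcyclobutane-1-carbonitrile (both C1 epimers) | N#CC1C[C@H](CO[Si](C)(C)C(C)(C)C)C1(C)C
F4 | step 4 | 1-[(1R,3S)-3-({[tert-butyl(dimethyl)silyl]oxy}methyl)-2,2-dimethylcyclobutyl]ethan-1-one | CC(=O)[C@@H]1C[C@H](CO[Si](C)(C)C(C)(C)C)C1(C)C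
F5 | step 14 | (3S)-3-[(2R,3S)-6-{[(1R,3S)-2,2-dimethyl-3-(prop-1-en-2-yl)cyclobutyl]methyl}-5,7-dihydroxy-2,3-dimethyl-4-oxo-3,4-dihydro-2H-chromen-8-yl]-3-phenylpropanoic acid | OC(=O)C[C@@H](c1ccccc1)c1c(O)c(C[C@H]2C[C@@H](C(C)=C)C2(C)C)c(O)c2C(=O)[C@@H](C)[C@@H](C)Oc12
F6 | step 11 | (2R,3S)-5-hydroxy-2,3-dimethyl-7-(prop-2-yn-1-yloxy)-2,3-dihydro-4H-chromen-4-one | O=C1[C@@H](C)[C@@H](C)Oc2cc(OCC#C)cc(O)c12
F7 | step 11 | (2R,3S)-5-hydroxy-2,3-dimethyl-2,3-dihydro-4H,8H-pyrano[2,3-f]chromen-4-one | O=C1[C@@H](C)[C@@H](C)Oc2c3C=CCOc3cc(O)c12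
F8 | step 11 | (2R,3S)-5-hydroxy-2,3-dimethyl-2,3-dihydro-4H,8H-pyrano[2,3-f]chromene-4,8-dione | O=C1[C@@H](C)[C@@H](C)Oc2c3C=CC(=O)Oc3cc(O)c12
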